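## Structural features

The target is a cyclohexane ring carrying a tertiary hydroxyl and a carboxylic acid at C1, a free secondary hydroxyl at C3, and two identical (E)-4-hydroxycinnamoyl (p-coumaroyl) esters at C4 and C5. The two benzene rings are joined to the core only through these ester chains. C3, C4 and C5 are contiguous stereocentres (O3 axial and cis to O4, O4 and O5 trans-diequatorial), and C1 is a fourth, 1,3-related to both C3 and C5. All four have the configuration of (−)-quinic acid, so no stereocentre has to be created. The fragile parts are the two conjugated esters (cleaved by nucleophilic base, isomerised to Z by light), the free phenols, and above all the O3 hydroxyl cis to the C4 ester, which permits 4→3 acyl migration as soon as base is present. The real difficulty is regiochemical: O4 and O5 must be acylated while O3, O1 and the carboxyl end up free, and every protecting group must leave without base. The core helps, because O5 is the only hydroxyl cis to the carboxyl; in the resulting 1,5-lactone O3 is the single exposed equatorial hydroxyl. The key step exploits the position of each ester carbonyl carbon between a ring oxygen (O4 or O5) and the α-carbon of an (E)-styryl unit: it can enter as carbon monoxide between an O–H bond and an alkenyl C–I bond, leaving every ring C–O bond and stereocentre untouched.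

## Logic of the disconnections

12 to 10. No skeletal bond is cut. Three O–Si bonds and the benzylic O–C bond of an ester are added in the retrosynthetic sense. The reason is that a free acid and free phenols would themselves be acylated in the carbonylation, and a free O3 would compete and later accept a migrating acyl group. The gain is a neutral compound that can be purified on silica. The demand on the forward step is that all four groups leave under acid or acidic fluoride only, with the benzylic cation trapped, passing through 11.

10 to 5, 8 and 9. At each of the two ester groups the acyl C–O bond to the ring oxygen and the acyl C–Cα bond to the styryl carbon are cut, four bonds in all. Cutting here makes the carbonyl carbons one-carbon units, so no activated cinnamic acid derivative has to be made or stored. The 25 carbons of the target fall into a seven-carbon chiral-pool core, two identical eight-carbon aryl-vinyl units and two molecules of 9. The demand is severe: an acyl–palladium intermediate must be captured twice by a hindered vicinal diol used as the limiting partner, with E geometry retained and O1 left alone.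

5 to 3. The benzylic O–C bond of the ester is cut and the acyl–O5 bond of the lactone is re-formed. In 3 the carboxyl and O5 protect each other and O3 is already distinguished. The demand is that the lactone be opened without moving the silyl group from O3 to the cis O4 and without liberating the hydroxy acid, which would close again; hence the carboxylate 4 is alkylated in the same flask.

3 to 2. The O3–Si bond is cut. In the bicyclic lactone O3–H is the only unhindered equatorial secondary hydroxyl (O4–H is axial, O1–H tertiary), so the differentiation costs one step. The demand is clean mono-silylation.

2 to 1. The acyl–O5 bond of the lactone is cut, arriving at the chiral-pool acid with all four stereocentres in place. The forward step needs only dehydrating acid.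

8 to 7. The Cα=Cβ double bond is cut, the iodine-bearing carbon coming from a one-carbon reagent. This reduces the aryl-vinyl unit to an aromatic aldehyde. The demand is high E selectivity, since the alkene geometry of the target is fixed here.

7 to 6. The aryl O–Si bond is cut. The phenol must be masked so that it cannot intercept the acyl–palladium species; the forward step is routine.

## Other disconnections considered

Alternative 1: The cut is the C1–O bond of the tertiary alcohol. The ring is taken from the shikimate series, where C1 is an enoate carbon, and the oxygen is added afterwards. In the forward key step the free allylic O3–H of the diacetal-protected methyl shikimate A1 would steer a hydroperoxide anion or a peracid to its own face of the C1=C2 bond, giving the epoxy ester A2 with the C1 configuration of 1.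
- In its favour: in A1 and A2 the trans-diequatorial O4/O5 pair is already tied in one acetal and O3 stands alone. This is exactly the differentiation the target needs, and here the alternative is the better plan: O3 could be capped and the 4,5-diol released without a silyl ether ever sitting next to a free cis hydroxyl under base.
- Against it: A2 carries an oxygen at C2 that the target lacks. It must be removed by breaking C2–O while C1–O stays, the opposite of the usual reductive opening of glycidic esters, so a detour through a C2 halide or selenide and a radical reduction is needed. The methyl ester must be exchanged for an acid-labile one before the cinnamoyl groups arrive, and the acid-labile diacetal must be removed in the presence of whatever caps O3.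
- Comparison: on structure it builds a stereocentre that 1 supplies for nothing. On mechanism the facial control by O3 is sound and about as dependable as any step of the chosen plan, but the C2 deoxygenation is less so. On step economy it is at least six operations longer to a compound of the type of 5, and it leaves the ester bonds to be made by the same carbonylation anyway.

Alternative 2: The cut is the ring bond C1–C2, tracing the carbocycle to the open-chain seven-carbon keto acid phosphate A3. In the forward key step the synthase, with its redox cofactor, would eliminate phosphate and close the ring by intramolecular aldol addition to give 3-dehydroquinic acid A4.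
- In its favour: one aqueous step without protecting groups makes the ring and the quaternary centre under complete enzymatic stereocontrol. In A4, C3 is a ketone, so the 4,5-diol is distinguished from C3 by oxidation level and not by a protecting group. On bond-forming power and on this built-in differentiation the alternative is the better plan.
- Against it: A3 is not a practical article of commerce and would itself have to be made enzymatically, and the enzyme has to be produced. A4 is a β-hydroxy ketone that readily loses the C1 hydroxyl by elimination, and its C4 ester would be an α-acyloxy ketone open to enolisation and acyl shift. At the end the C3 carbonyl must be reduced from the equatorial side to the axial alcohol in the presence of two conjugated esters.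
- Comparison: 1 is the cheap reduced form of A4, so constructing the ring is redundant. On mechanism the aldol closure is beyond reproach; on reliability of the later steps and on step count from purchasable material the chosen plan is clearly ahead.

Alternative 3: The cuts are the ring bonds C1–C6 and C2–C3, a [4+2] retron in a cyclohex-3-ene that carries the future C1 substituents. In the forward key step buta-1,3-diene A5 and 2-(benzoyloxy)acrolein A6, activated by a chiral diammonium salt, would give the aldehyde A7 with the quaternary centre set.
- In its favour: the route is fully synthetic, so either enantiomer and labelled or modified cores become available, which the chiral pool cannot offer; this is a genuine advantage. The cycloaddition is a well-understood step and in mechanistic reliability the equal of the carbonylation.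
- Against it: A7 holds one of the four stereocentres and one of the four ring oxygens. The rest must follow by oxidation to the acid, halolactonisation (relaying the carboxyl to the cis oxygen at the future C5), elimination, dihydroxylation anti to the lactone bridge and benzoate removal.
- Comparison: this sequence converges on the very lactone 2 that the chosen plan reaches in one step from 1, so it costs roughly six to eight additional steps. Enantiomeric purity would rest on a catalyst instead of being inherent.

Key step: step 6

Remark on the chemistry: ring positions are numbered so that O5 is the lactone-forming oxygen (cis to the carboxyl) and O3 the axial oxygen cis to O4. Read this way the target, diol 5 and bis-ester 10 all have the configuration of (−)-quinic acid and the silyl ether of 5 sits on O3, so no structure needed correcting. The changes to the plan are that the hydroxy acid is never liberated on the way to 5, that an acyl-transfer co-catalyst is added to the carbonylation, and that the two deprotections are run in one flask.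

## Route

Step 1
Reactants: 1 (−)-quinic acid [(1S,3R,4S,5R)-1,3,4,5-tetrahydroxycyclohexane-1-carboxylic acid]
Product: 2 quinide [(−)-quinic acid 1,5-lactone; (1S,3R,4R,5R)-1,3,4-trihydroxy-6-oxabicyclo[3.2.1]octan-7-one]
Conditions: p-TsOH·H2O (cat.), toluene/DMF, reflux, Dean–Stark
Reagents that add atoms: none
Why: Acid-catalysed lactonisation (intramolecular Fischer esterification); only O5 is cis to the carboxyl, so only the 1,5-γ-lactone can close once the chair inverts, and azeotropic removal of water should drive it to completion without touching any stereocentre.

Step 2
Reactants: 2 quinide
Product: 3 3-O-(tert-butyldimethylsilyl)quinide [(1R,3R,4S,5R)-3-(tert-butyldimethylsilyloxy)-1,4-dihydroxy-6-oxabicyclo[3.2.1]octan-7-one]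
Conditions: TBSCl (1.1 equiv), imidazole, DMF, 0 °C
Reagents that add atoms: tert-butyldimethylsilyl chloride, CC(C)(C)[Si](C)(C)Cl
Why: Regioselective silylation of a secondary alcohol; in the bicyclic lactone O3–H is equatorial and open, O4–H is axial and flanked by two syn-axial C–H bonds, and O1–H is tertiary, so one equivalent of a bulky silyl chloride should react at O3 only.

Step 3
Reactants: 3 3-O-(tert-butyldimethylsilyl)quinide
Product: 5 4-methoxybenzyl 3-O-(tert-butyldimethylsilyl)quinate, via lithium 3-O-(tert-butyldimethylsilyl)quinate 4 (not isolated)
Conditions: LiOH·H2O (1.05 equiv), THF/H2O, 0 °C; evaporate to dryness; then PMBCl, Bu4NI (cat.), DMF, rt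
Reagents that add atoms: lithium hydroxide, [Li+].[OH-]; 4-methoxybenzyl chloride, COc1ccc(CCl)cc1
Why: Saponification of the strained γ-lactone followed by SN2 O-alkylation of the carboxylate; one equivalent of hydroxide at 0 °C should be consumed by the lactone before it can move the silyl group to the cis O4, and because the hydroxy acid is never set free it cannot close back to 3. Under the non-basic alkylation conditions only the carboxylate is nucleophilic, so O1, O4 and O5 stay free and the ring relaxes to the chair with O4–H and O5–H equatorial.

Step 4
Reactants: 6 4-hydroxybenzaldehyde
Product: 7 4-(tert-butyldimethylsilyloxy)benzaldehyde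
Conditions: TBSCl, imidazole, CH2Cl2, rt
Reagents that add atoms: tert-butyldimethylsilyl chloride, CC(C)(C)[Si](C)(C)Cl
Why: Standard silylation of a phenol; the silyl ether keeps the phenol from competing as a nucleophile in the carbonylation and leaves in the same operation as the O3 silyl group at the end.

Step 5
Reactants: 7 4-(tert-butyldimethylsilyloxy)benzaldehyde
Product: 8 (E)-tert-butyl[4-(2-iodovinyl)phenoxy]dimethylsilane
Conditions: CHI3 (2 equiv), CrCl2 (6 equiv), THF/1,4-dioxane, 0 °C → rt, dark
Reagents that add atoms: iodoform, IC(I)I
Why: Takai olefination; the geminal dichromium carbenoid formed from CHI3 and CrCl2 adds to the aldehyde and the β-oxido organochromium intermediate eliminates anti, which for aromatic aldehydes should give the E-alkenyl iodide predominantly.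

Step 6
Reactants: 5 4-methoxybenzyl 3-O-(tert-butyldimethylsilyl)quinate; 8 (E)-tert-butyl[4-(2-iodovinyl)phenoxy]dimethylsilane (two molecules incorporated); 9 carbon monoxide (two molecules incorporated)
Product: 10 4-methoxybenzyl 3-O-(tert-butyldimethylsilyl)-4,5-bis-O-[(E)-4-(tert-butyldimethylsilyloxy)cinnamoyl]quinate
Conditions: Pd(OAc)2 (10 mol %), 4,5-bis(diphenylphosphino)-9,9-dimethylxanthene (12 mol %), i-Pr2NEt (4 equiv), DMAP (0.5 equiv), CO (1 atm), 8 (3 equiv), 4 Å MS, toluene, 50 °C, dark
Reagents that add atoms: none
Why: Pd(OAc)2 is reduced in the flask to a zerovalent palladium–diphosphine complex, which inserts into the C(sp2)–I bond of 8 with retention of the E geometry, and CO then inserts into the styryl–palladium bond to give an (E)-cinnamoyl–palladium iodide. The acyl group is passed to oxygen either by base-assisted alcoholysis at the metal or, faster for a hindered secondary alcohol, through an N-acylpyridinium ion formed with DMAP, while i-Pr2NEt takes up HI and zerovalent palladium is released; two such cycles should acylate O5 and then O4. The closest known reaction type is the palladium-catalysed alkoxycarbonylation of alkenyl and aryl halides (Heck carbonylation), here with the alcohol as the limiting partner and the iodide in excess. No ring is closed and no stereocentre is created; the four ring stereocentres are spectators and both alkene geometries are inherited from 8. The selectivity required is O4 and O5 against O1 and O3: O3 is blocked as its silyl ether, and the tertiary O1–H next to the ester carbonyl is too hindered to intercept the acyl donor. The wide bite angle of the xanthene diphosphine should speed the ester-forming elimination and keep the catalyst intact under 1 atm of CO, so that double carbonylation and Heck-type coupling of 8 with the new cinnamate do not compete. Early acylation of O5 also removes the only hydroxyl able to close back onto the benzylic ester.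

Step 7
Reactants: 10 4-methoxybenzyl 3-O-(tert-butyldimethylsilyl)-4,5-bis-O-[(E)-4-(tert-butyldimethylsilyloxy)cinnamoyl]quinate
Product: 12 target, via 3-O-(tert-butyldimethylsilyl)-4,5-bis-O-[(E)-4-(tert-butyldimethylsilyloxy)cinnamoyl]quinic acid 11 (not isolated)
Conditions: CF3CO2H/CH2Cl2 (1:4), anisole (10 equiv), 0 °C; evaporate with toluene; then HF·pyridine, pyridine/THF, 0 °C → rt, dark
Reagents that add atoms: none
Why: Acidolysis of the 4-methoxybenzyl ester (SN1 cleavage, the benzylic cation being trapped by anisole) followed by fluoride-mediated cleavage of the three silyl ethers in a medium that stays acidic, so that neither acyl migration from O4 to O3 nor ester solvolysis is promoted. Extraction of the acid into ethyl acetate from water at pH 3 and reversed-phase chromatography avoid any basic work-up, and neither reagent touches the cinnamoyl esters, the E alkenes or the ring stereocentres.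

## Compound list

1 | (−)-quinic acid | O[C@@H]1[C@H](O)C[C@@](O)(C(=O)O)C[C@H]1O | starting material
2 | quinide, (−)-quinic acid 1,5-lactone | O[C@@H]1[C@H](O)C[C@]2(O)C[C@H]1OC2=O | intermediate
3 | 3-O-(tert-butyldimethylsilyl)quinide | O[C@@H]1[C@H](O[Si](C)(C)C(C)(C)C)C[C@]2(O)C[C@H]1OC2=O | intermediate
4 | lithium 3-O-(tert-butyldimethylsilyl)quinate | O[C@@H]1[C@H](O[Si](C)(C)C(C)(C)C)C[C@@](O)(C(=O)[O-])C[C@H]1O.[Li+] | intermediate (not isolated)
5 | 4-methoxybenzyl 3-O-(tert-butyldimethylsilyl)quinate | O[C@@H]1[C@H](O[Si](C)(C)C(C)(C)C)C[C@@](O)(C(=O)OCc2ccc(OC)cc2)C[C@H]1O | intermediate
6 | 4-hydroxybenzaldehyde | O=Cc1ccc(O)cc1 | starting material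
7 | 4-(tert-butyldimethylsilyloxy)benzaldehyde | O=Cc1ccc(O[Si](C)(C)C(C)(C)C)cc1 | intermediate
8 | (E)-tert-butyl[4-(2-iodovinyl)phenoxy]dimethylsilane | I/C=C/c1ccc(O[Si](C)(C)C(C)(C)C)cc1 | intermediate
9 | carbon monoxide | [C-]#[O+] | starting material
10 | 4-methoxybenzyl 3-O-(tert-butyldimethylsilyl)-4,5-bis-O-[(E)-4-(tert-butyldimethylsilyloxy)cinnamoyl]quinate | O=C(/C=C/c1ccc(O[Si](C)(C)C(C)(C)C)cc1)O[C@@H]1[C@H](O[Si](C)(C)C(C)(C)C)C[C@@](O)(C(=O)OCc2ccc(OC)cc2)C[C@H]1OC(=O)/C=C/c1ccc(O[Si](C)(C)C(C)(C)C)cc1 | intermediate
11 | 3-O-(tert-butyldimethylsilyl)-4,5-bis-O-[(E)-4-(tert-butyldimethylsilyloxy)cinnamoyl]quinic acid | O=C(/C=C/c1ccc(O[Si](C)(C)C(C)(C)C)cc1)O[C@@H]1[C@H](O[Si](C)(C)C(C)(C)C)C[C@@](O)(C(=O)O)C[C@H]1OC(=O)/C=C/c1ccc(O[Si](C)(C)C(C)(C)C)cc1 | intermediate (not isolated)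
12 | target | O=C(/C=C/c1ccc(O)cc1)O[C@@H]1[C@H](O)C[C@@](O)(C(=O)O)C[C@H]1OC(=O)/C=C/c1ccc(O)cc1 | target

## Step count and least certain steps

Total: 7 steps. Longest linear sequence: 5 steps (1 → 2 → 3 → 5 → 10 → 12); the aryl branch adds steps 4 and 5.

Step 6 (key step). The most likely failure is stalling after the first acylation. Capture of the acyl–palladium or acylpyridinium intermediate by the hindered O4–H is slow, so the intermediate may be lost to traces of water, or the catalyst may fall out as palladium metal under CO. A second possibility is amine-promoted closure of O5 onto the benzylic ester before O5 is acylated. The fallback sets out from 8 (with 5 as the alcohol) and returns at 10; it separates carbonylation from esterification. 8 would be carbonylated with water as nucleophile (Pd(OAc)2, the same diphosphine, CO 1 atm, H2O, i-Pr2NEt, 1,4-dioxane, 50 °C) to (E)-4-(tert-butyldimethylsilyloxy)cinnamic acid F1. Under neutral conditions 1-chloro-N,N,2-trimethylprop-1-en-1-amine would convert this into (E)-4-(tert-butyldimethylsilyloxy)cinnamoyl chloride F2. Diol 5 would then be acylated twice with F2 (pyridine, DMAP, CH2Cl2, 0 °C → rt) to give 10.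

Step 3. The most likely failure is migration of the silyl group from O3 to the cis O4 while hydroxide is present, or incomplete alkylation of the poorly soluble lithium carboxylate followed by re-closure of the lactone on work-up. The fallback sets out from 2 and returns at 12; it caps O3 with a group that cannot migrate. Stannylene-mediated alkylation of 2 (Bu2SnO, toluene, reflux; then PMBCl, CsF, DMF), which favours the equatorial oxygen of a cis-diol, would give 3-O-(4-methoxybenzyl)quinide F3. Opening and alkylation as in step 3 would give 4-methoxybenzyl 3-O-(4-methoxybenzyl)quinate F4. Carbonylation with 8 and 9 as in step 6 would give 4-methoxybenzyl 3-O-(4-methoxybenzyl)-4,5-bis-O-[(E)-4-(tert-butyldimethylsilyloxy)cinnamoyl]quinate F5. CF3CO2H with anisole would remove the benzylic ester and ether together to give 4,5-bis-O-[(E)-4-(tert-butyldimethylsilyloxy)cinnamoyl]quinic acid F6, and HF·pyridine would then free the two phenols to give 12.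

Step 7. The most likely failure is slow cleavage of the hindered axial O3 silyl ether, which forces long exposure and so invites acyl migration towards O3 or partial loss of an ester. Incomplete trapping of the benzylic cation, leading to alkylation of the aromatic rings, is the second concern. The fallback sets out from 10 and returns at 12; it reverses the order and isolates the intermediate. HF·pyridine alone would convert 10 into the target's 4-methoxybenzyl ester F7, a neutral ester that can be driven to completion, purified on silica and checked for regiochemical integrity. A brief acidolysis (CF3CO2H, anisole, CH2Cl2, 0 °C) would then give 12.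

Step 5. The most likely failure is erosion of the E selectivity or reductive loss of iodine from the electron-rich, light-sensitive alkenyl iodide in the presence of excess divalent chromium. The fallback sets out from 7 and returns at 8; it fixes the geometry by syn addition to an alkyne. Colvin homologation of 7 (Me3SiCHN2, LDA, THF, −78 °C → rt) would give tert-butyl(4-ethynylphenoxy)dimethylsilane F8. Hydrozirconation with Cp2Zr(H)Cl followed by I2 would give 8 as the E isomer only.

## Further compounds

F1 | step 6 | (E)-4-(tert-butyldimethylsilyloxy)cinnamic acid | OC(=O)/C=C/c1ccc(O[Si](C)(C)C(C)(C)C)cc1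
F2 | step 6 | (E)-4-(tert-butyldimethylsilyloxy)cinnamoyl chloride | ClC(=O)/C=C/c1ccc(O[Si](C)(C)C(C)(C)C)cc1
F3 | step 3 | 3-O-(4-methoxybenzyl)quinide | O[C@@H]1[C@H](OCc3ccc(OC)cc3)C[C@]2(O)C[C@H]1OC2=O
F4 | step 3 | 4-methoxybenzyl 3-O-(4-methoxybenzyl)quinate | O[C@@H]1[C@H](OCc2ccc(OC)cc2)C[C@@](O)(C(=O)OCc2ccc(OC)cc2)C[C@H]1O
F5 | step 3 | 4-methoxybenzyl 3-O-(4-methoxybenzyl)-4,5-bis-O-[(E)-4-(tert-butyldimethylsilyloxy)cinnamoyl]quinate | O=C(/C=C/c1ccc(O[Si](C)(C)C(C)(C)C)cc1)O[C@@H]1[C@H](OCc2ccc(OC)cc2)C[C@@](O)(C(=O)OCc2ccc(OC)cc2)C[C@H]1OC(=O)/C=C/c1ccc(O[Si](C)(C)C(C)(C)C)cc1
F6 | step 3 | 4,5-bis-O-[(E)-4-(tert-butyldimethylsilyloxy)cinnamoyl]quinic acid | O=C(/C=C/c1ccc(O[Si](C)(C)C(C)(C)C)cc1)O[C@@H]1[C@H](O)C[C@@](O)(C(=O)O)C[C@H]1OC(=O)/C=C/c1ccc(O[Si](C)(C)C(C)(C)C)cc1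
F7 | step 7 | 4-methoxybenzyl ester of the target | O=C(/C=C/c1ccc(O)cc1)O[C@@H]1[C@H](O)C[C@@](O)(C(=O)OCc2ccc(OC)cc2)C[C@H]1OC(=O)/C=C/c1ccc(O)cc1
F8 | step 5 | tert-butyl(4-ethynylphenoxy)dimethylsilane | C#Cc1ccc(O[Si](C)(C)C(C)(C)C)cc1
A1 | alternative 1 | methyl 4,5-O-(2,3-dimethoxybutane-2,3-diyl)shikimate | COC(=O)C1=C[C@@H](O)[C@H]2O[C@](C)(OC)[C@@](C)(OC)O[C@@H]2C1
A2 | alternative 1 | methyl 1,2-anhydro-4,5-O-(2,3-dimethoxybutane-2,3-diyl)-2-hydroxyquinate (epoxide cis to the 3-hydroxyl) | COC(=O)[C@]12O[C@H]1[C@@H](O)[C@H]3O[C@](C)(OC)[C@@](C)(OC)O[C@@H]3C2
A3 | alternative 2 | 3-deoxy-D-arabino-hept-2-ulosonic acid 7-phosphate | OC(=O)C(=O)C[C@@H](O)[C@H](O)[C@H](O)COP(=O)(O)O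
A4 | alternative 2 | 3-dehydroquinic acid | O[C@@H]1C(=O)C[C@@](O)(C(=O)O)C[C@H]1O
A5 | alternative 3 | buta-1,3-diene | C=CC=C
A6 | alternative 3 | 2-(benzoyloxy)acrolein | O=CC(=C)OC(=O)c1ccccc1
A7 | alternative 3 | (S)-1-formylcyclohex-3-en-1-yl benzoate | O=C[C@]1(OC(=O)c2ccccc2)CCC=CC1
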